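**Strategy.** The hexasubstituted A ring (C4a–C5–C6–C7–C8–C8a) is not bought as a polyoxygenated acetophenone but grown last onto a preformed 2-aryl-3-methoxy-4-pyranone (rings B and C). C5–C8, a vicinal dimethoxy pair flanked by para oxygens, are the four carbons of dimethyl squarate; C8a and C4a are C6 and C5 of the pyranone. Thermal ring expansion (Moore rearrangement) of a 4-pyranonyl-2,3,4-trimethoxycyclobutenone, by 4π ring opening to a dienylketene and 6π electrocyclization, forms the C4a–C5 bond, closes the benzene ring and delivers 5-OH and 8-OMe already differentiated, so the target emerges directly from the key step.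

Key step: step 5

Remark: the target has no stereocentre and no configurationally stable axis, so "single enantiomer" is moot and the achiral compound is made as drawn; 9 and 11 are racemic intermediates whose stereocentres vanish in step 5.

**Step 1**
Reactants: 1 3-hydroxy-4H-pyran-4-one (pyromeconic acid)
Product: 2 3-hydroxy-2-iodo-4H-pyran-4-one
Conditions: NIS (1.05 equiv), MeCN, 0 °C → rt, dark
Reagents that add atoms: N-iodosuccinimide (NIS), O=C1CCC(=O)N1I
Why: Electrophilic iodination of the enol at C2, the enol β-carbon ortho to the hydroxyl, which is the position at which 3-hydroxy-4-pyranones undergo halogenation, Mannich and aldol reactions.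

**Step 2**
Reactants: 2 3-hydroxy-2-iodo-4H-pyran-4-one
Product: 3 2-iodo-3-methoxy-4H-pyran-4-one
Conditions: MeI (1.5 equiv), K2CO3, acetone, 40 °C
Reagents that add atoms: iodomethane (MeI), CI
Why: Williamson O-methylation of the acidic enolic hydroxyl under mild carbonate conditions.

**Step 3**
Reactants: 3 2-iodo-3-methoxy-4H-pyran-4-one; 4 (4-methoxyphenyl)boronic acid
Product: 5 3-methoxy-2-(4-methoxyphenyl)-4H-pyran-4-one
Conditions: Pd(dppf)Cl2 (3 mol %), K2CO3, dioxane/H2O 9:1, 70 °C
Reagents that add atoms: none
Why: Suzuki–Miyaura coupling at the C2–I bond of a vinylogous acyl iodide, which should undergo fast oxidative addition, under carbonate conditions mild enough to spare the pyranone ring.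

**Step 4**
Reactants: 5 3-methoxy-2-(4-methoxyphenyl)-4H-pyran-4-one; 6 dimethyl squarate (3,4-dimethoxycyclobut-3-ene-1,2-dione)
Product: 9 2,3,4-trimethoxy-4-[5-methoxy-6-(4-methoxyphenyl)-4-oxo-4H-pyran-2-yl]cyclobut-2-en-1-one (racemic), via 6-lithiopyranone 7 (not isolated), via lithium alkoxide 8 (not isolated)
Conditions: LiTMP (1.1 equiv), THF, −78 °C, 20 min; cannulate into 6 (1.3 equiv), THF, −78 °C; MeOTf (1.3 equiv), −78 → −20 °C
Reagents that add atoms: methyl trifluoromethanesulfonate (MeOTf), COS(=O)(=O)C(F)(F)F
Why: A hindered lithium amide should remove the C6–H next to the ring oxygen (the site at which chromones and 4-pyranones are metalated, giving an alkenyllithium that has no β-leaving group), this adds 1,2 to one carbonyl of dimethyl squarate at −78 °C, and the tertiary lithium alkoxide, far more nucleophilic than the pyranone carbonyl, is O-methylated by MeOTf, which is the standard organolithium addition/alkoxide trapping entry to 4-alkoxycyclobutenones; the new quaternary centre forms as a racemate and is erased in step 5.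

**Step 5**
Reactants: 9 2,3,4-trimethoxy-4-[5-methoxy-6-(4-methoxyphenyl)-4-oxo-4H-pyran-2-yl]cyclobut-2-en-1-one
Product: 12 5-hydroxy-3,6,7,8-tetramethoxy-2-(4-methoxyphenyl)-4H-chromen-4-one (5-hydroxyauranetin), via dienylketene 10 (not isolated), via cyclohexadienone tautomer 11 (not isolated)
Conditions: p-xylene (degassed, 0.02 M), 140 °C, Ar
Reagents that add atoms: none
Why: Thermal 4π-conrotatory electrocyclic opening of the cyclobutenone C1–C4 bond should give dienylketene 10, and because the C4 methoxy donor rotates outward (torquoselectivity) the pyranonyl group turns inward and sits cis to the ketene. A 6π-disrotatory electrocyclization of the ketene C=C, the central enol ether C=C and the pyranone C5=C6 bond then forms the C4a–C5 bond and closes the six-membered A ring as dienone 11, whose C4a–H enolizes at once to the phenol, driven by aromatization and the C5–OH···O=C4 hydrogen bond. The closest known reaction type is the Moore rearrangement of 4-alkenyl- and 4-(hetero)aryl-4-alkoxycyclobutenones to hydroquinone monoethers. No stereocentre is created, and the racemic centres of 9 (C4) and 11 (C4a) disappear on aromatization. Regioselectivity is secured by the substrate, since the only neighbour of the attachment carbon that can bond to the ketene carbon is pyranone C5 (the other neighbour is the ring oxygen). The ether at cyclobutenone C4 becomes 8-OMe and the ketene oxygen becomes 5-OH, so no late selective methylation or demethylation is needed.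

**Compound list**
1 | 3-hydroxy-4H-pyran-4-one (pyromeconic acid) | O=c1ccocc1O | starting material
2 | 3-hydroxy-2-iodo-4H-pyran-4-one | O=c1ccoc(I)c1O | intermediate
3 | 2-iodo-3-methoxy-4H-pyran-4-one | COc1c(I)occc1=O | intermediate
4 | (4-methoxyphenyl)boronic acid | COc1ccc(B(O)O)cc1 | starting material
5 | 3-methoxy-2-(4-methoxyphenyl)-4H-pyran-4-one | COc1ccc(-c2occc(=O)c2OC)cc1 | intermediate
6 | dimethyl squarate (3,4-dimethoxycyclobut-3-ene-1,2-dione) | COC1=C(OC)C(=O)C1=O | starting material
7 | 6-lithio-3-methoxy-2-(4-methoxyphenyl)-4H-pyran-4-one | [Li]c1cc(=O)c(OC)c(-c2ccc(OC)cc2)o1 | intermediate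
8 | lithium 2,3-dimethoxy-1-[5-methoxy-6-(4-methoxyphenyl)-4-oxo-4H-pyran-2-yl]-4-oxocyclobut-2-en-1-olate (racemic) | [Li]OC1(c2cc(=O)c(OC)c(-c3ccc(OC)cc3)o2)C(=O)C(OC)=C1OC | intermediate
9 | 2,3,4-trimethoxy-4-[5-methoxy-6-(4-methoxyphenyl)-4-oxo-4H-pyran-2-yl]cyclobut-2-en-1-one (racemic) | COC1(c2cc(=O)c(OC)c(-c3ccc(OC)cc3)o2)C(=O)C(OC)=C1OC | intermediate
10 | (3Z)-2,3,4-trimethoxy-4-[5-methoxy-6-(4-methoxyphenyl)-4-oxo-4H-pyran-2-yl]buta-1,3-dien-1-one (dienylketene) | O=C=C(OC)/C(OC)=C(/OC)c1cc(=O)c(OC)c(-c2ccc(OC)cc2)o1 | intermediate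
11 | 3,6,7,8-tetramethoxy-2-(4-methoxyphenyl)-4aH-chromene-4,5-dione (racemic) | COc1ccc(C2=C(OC)C(=O)C3C(=O)C(OC)=C(OC)C(OC)=C3O2)cc1 | intermediate
12 | 5-hydroxy-3,6,7,8-tetramethoxy-2-(4-methoxyphenyl)-4H-chromen-4-one (5-hydroxyauranetin) | COc1ccc(-c2oc3c(OC)c(OC)c(OC)c(O)c3c(=O)c2OC)cc1 | target

**Total step count:** 5
**Longest linear sequence:** 5 steps (1 → 2 → 3 → 5 → 9 → 12)

**Steps most likely to fail**

1. Step 4. The lithiated pyranone may add in conjugate fashion to pyranone that is not yet metalated, part of the deprotonation may occur at C5 (followed by ring opening), or MeOTf may alkylate the pyranone carbonyl instead of the hindered alkoxide. Fallback (sets out from 5, comes back at 7): zincation of 5 with TMPZnCl·LiCl (THF, 25 °C), a base that metalates 4-pyranones next to the ring oxygen without self-addition, should give chloro[5-methoxy-6-(4-methoxyphenyl)-4-oxo-4H-pyran-2-yl]zinc F1 (not isolated). Iodinolysis with I2 should then give 6-iodo-3-methoxy-2-(4-methoxyphenyl)-4H-pyran-4-one F2, which is purified. Iodine–lithium exchange (t-BuLi, 2 equiv, THF/Et2O, −100 °C) then generates 7 with defined regiochemistry and in the absence of unmetalated pyranone and amine, and the route resumes at 7 with the addition to 6.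

2. Step 5. At 140 °C the tertiary methyl ether may ionise before ring opening, or the dienylketene may be diverted to oligomers if closure onto the cross-conjugated pyranone C5=C6 bond is slow. Fallback (sets out from 8, comes back at 12): 8 is quenched with aqueous NH4Cl instead of MeOTf to give the carbinol 4-hydroxy-2,3-dimethoxy-4-[5-methoxy-6-(4-methoxyphenyl)-4-oxo-4H-pyran-2-yl]cyclobut-2-en-1-one F3. Free 4-hydroxycyclobutenones open at lower temperature (degassed toluene, 80–110 °C) and with a still stronger outward preference of the oxygen substituent. F3 should therefore pass through the hydroxy-dienylketene (3Z)-4-hydroxy-2,3-dimethoxy-4-[5-methoxy-6-(4-methoxyphenyl)-4-oxo-4H-pyran-2-yl]buta-1,3-dien-1-one F4 and the dienone 8-hydroxy-3,6,7-trimethoxy-2-(4-methoxyphenyl)-4aH-chromene-4,5-dione F5 to the hydroquinone 5,8-dihydroxy-3,6,7-trimethoxy-2-(4-methoxyphenyl)-4H-chromen-4-one F6, handled under argon (any quinone formed by air is reduced back with Na2S2O4). Mono-O-methylation of F6 (MeI 1.1 equiv, K2CO3, acetone, rt) should occur at the free 8-OH, the 5-OH being deactivated by its hydrogen bond to C4=O, and gives 12.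

3. Step 3. Attack of the aqueous base at C2 of the vinylogous acyl iodide (ipso-substitution and ring opening) or protodeiodination may outrun transmetalation. Fallback (sets out from 3, comes back at 5): the polarity of the coupling is reversed and base is avoided. Zinc insertion into 3 (Zn dust, LiCl, THF, 25 °C) should give iodo(3-methoxy-4-oxo-4H-pyran-2-yl)zinc F7, which is cross-coupled under Negishi conditions with 4-iodoanisole (COc1ccc(I)cc1; Pd(PPh3)4 cat., THF, 50 °C) to give 5.

**Further compounds**
F1 | step 4 | chloro[5-methoxy-6-(4-methoxyphenyl)-4-oxo-4H-pyran-2-yl]zinc | Cl[Zn]c1cc(=O)c(OC)c(-c2ccc(OC)cc2)o1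
F2 | step 4 | 6-iodo-3-methoxy-2-(4-methoxyphenyl)-4H-pyran-4-one | COc1ccc(-c2oc(I)cc(=O)c2OC)cc1
F3 | step 5 | 4-hydroxy-2,3-dimethoxy-4-[5-methoxy-6-(4-methoxyphenyl)-4-oxo-4H-pyran-2-yl]cyclobut-2-en-1-one (racemic) | OC1(c2cc(=O)c(OC)c(-c3ccc(OC)cc3)o2)C(=O)C(OC)=C1OC
F4 | step 5 | (3Z)-4-hydroxy-2,3-dimethoxy-4-[5-methoxy-6-(4-methoxyphenyl)-4-oxo-4H-pyran-2-yl]buta-1,3-dien-1-one | O=C=C(OC)/C(OC)=C(/O)c1cc(=O)c(OC)c(-c2ccc(OC)cc2)o1
F5 | step 5 | 8-hydroxy-3,6,7-trimethoxy-2-(4-methoxyphenyl)-4aH-chromene-4,5-dione (racemic) | COc1ccc(C2=C(OC)C(=O)C3C(=O)C(OC)=C(OC)C(O)=C3O2)cc1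
F6 | step 5 | 5,8-dihydroxy-3,6,7-trimethoxy-2-(4-methoxyphenyl)-4H-chromen-4-one | COc1ccc(-c2oc3c(O)c(OC)c(OC)c(O)c3c(=O)c2OC)cc1
F7 | step 3 | iodo(3-methoxy-4-oxo-4H-pyran-2-yl)zinc | COc1c([Zn]I)occc1=O
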